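**Synthesis proposal for CNP0292517.0 (linear heptameric phlorethol, rings A to G)**

Retrosynthesis: all six diaryl ether C–O bonds are cut with inverted polarity, so that the oxygen-flanked ring carbon is the electrophile (a C–F bond) and the neighbouring ring supplies the phenoxide; twelve of the eighteen hydroxyls are traced back to formyl groups.
Enabling feature: every ether oxygen sits on a ring carbon whose ortho or para positions carry OH (ring A C1 with C2-OH and C6-OH; rings B, D and F C4 with C3-OH and C5-OH; rings C and E C2 with C3-OH ortho and C5-OH para), so each of these twelve OH groups can start as a CHO that activates fluoride displacement at exactly that carbon.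
Forward: three fluoro-isophthalaldehyde monomers (one for rings B, D, F; one for rings C, E; one for ring A) and a ring G phenol are prepared, and the chain is joined from the G end by six SNAr etherifications in the order G–F, F–E, E–D, D–C, C–B, B–A.
A single twelvefold Baeyer–Villiger oxidation with formate methanolysis then turns every CHO into OH, and hydrogenolysis of six benzyl ethers ends the route; no ring is formed, all seven benzene rings are bought.
Stereochemistry: none to set, the target has no stereocentre and no configurationally stable axis.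

Key step: step 23

Remark: the three starting materials are taken as purchasable, and the terminal ring A is carried as a benzyl ether instead of a MOM ether so that the last deprotections release no formaldehyde equivalent beside the electron-rich rings.

**Monomer for rings B, D and F, and monomer for ring A**

Step 1
Reactants: 1 4-fluoro-3,5-dimethylphenol
Product: 2 4-fluoro-3,5-dimethylphenyl acetate
Conditions: Ac2O, pyridine, DMAP (cat.), CH2Cl2, 0 °C to rt
Reagents that add atoms: acetic anhydride CC(=O)OC(C)=O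
Why: DMAP-catalysed O-acetylation of a phenol; the ester tempers the ring so that the radical bromination that follows is not diverted to electrophilic ring bromination.

Step 2
Reactants: 2 4-fluoro-3,5-dimethylphenyl acetate
Product: 3 3,5-bis(dibromomethyl)-4-fluorophenyl acetate
Conditions: NBS (4.4 equiv), AIBN (cat.), PhCF3, reflux, hν
Reagents that add atoms: N-bromosuccinimide O=C1CCC(=O)N1Br
Why: Wohl–Ziegler benzylic bromination, which should stop at two bromines per methyl group because a third is sterically and electronically disfavoured beside the ortho fluorine.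

Step 3
Reactants: 3 3,5-bis(dibromomethyl)-4-fluorophenyl acetate
Product: 5 2-fluoro-5-hydroxyisophthalaldehyde, via 4-fluoro-3,5-diformylphenyl acetate 4 (not isolated)
Conditions: AgNO3 (4.4 equiv), THF/H2O 3:1, 60 °C, dark; filter; then 3 M HCl, 60 °C
Reagents that add atoms: water O
Why: Silver-assisted hydrolysis of the benzal bromides gives the dialdehyde and acid-catalysed ester hydrolysis then frees the phenol, the medium staying acidic so that no phenoxide arises that could attack the now activated C–F bond.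

Step 4
Reactants: 5 2-fluoro-5-hydroxyisophthalaldehyde
Product: 6 2-fluoro-5-(methoxymethoxy)isophthalaldehyde
Conditions: MOMCl (3 equiv), CH2Cl2, 0 °C; iPr2NEt (1.5 equiv) added dropwise last
Reagents that add atoms: chloromethyl methyl ether COCCl
Why: MOM ether formation on a phenol; with the chloride in excess and the base added last, O-alkylation of the weakly nucleophilic 3,5-diformylphenoxide by the oxocarbenium-like electrophile should outrun intermolecular SNAr on the fluoride.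

Step 5
Reactants: 5 2-fluoro-5-hydroxyisophthalaldehyde
Product: 7 5-(benzyloxy)-2-fluoroisophthalaldehyde
Conditions: BnOH, PPh3, DIAD, THF, 0 °C to rt
Reagents that add atoms: benzyl alcohol OCc1ccccc1
Why: Mitsunobu etherification, in which the phenoxide exists only as an ion pair beside the benzyloxyphosphonium ion, so benzylation should be faster than the self-condensation by SNAr that a carbonate/benzyl bromide alkylation would risk.

**Monomer for rings C and E**

Step 6
Reactants: 8 3-fluoro-4-hydroxybenzaldehyde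
Product: 9 3-fluoro-4-(methoxymethoxy)benzaldehyde
Conditions: MOMCl, iPr2NEt, CH2Cl2, 0 °C to rt
Reagents that add atoms: chloromethyl methyl ether COCCl
Why: Routine MOM protection of a phenol; this acetal is the group that later unmasks the chain-carrying oxygen under acid without touching benzyl ethers.

Step 7
Reactants: 9 3-fluoro-4-(methoxymethoxy)benzaldehyde
Product: 11 3-fluoro-4-(methoxymethoxy)phenol, via 3-fluoro-4-(methoxymethoxy)phenyl formate 10 (not isolated)
Conditions: mCPBA, CH2Cl2, rt; then K2CO3 (cat.), MeOH, 0 °C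
Reagents that add atoms: meta-chloroperbenzoic acid OOC(=O)c1cccc(Cl)c1
Why: Baeyer–Villiger oxidation of a 4-alkoxybenzaldehyde goes with aryl migration because of the para oxygen donor, and the formate is transesterified by methanol under mild base that leaves the MOM ether intact.

Step 8
Reactants: 11 3-fluoro-4-(methoxymethoxy)phenol
Product: 12 3-fluoro-2,6-bis(hydroxymethyl)-4-(methoxymethoxy)phenol
Conditions: 37% aq. CH2O (10 equiv), NaOH (1.2 equiv), H2O/THF, rt to 40 °C, several days; AcOH to pH 6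
Reagents that add atoms: formaldehyde C=O
Why: Lederer–Manasse hydroxymethylation, in which the phenoxide is attacked by formaldehyde only at its two ortho positions because the para position is blocked by the MOM ether, which is stable to aqueous base.

Step 9
Reactants: 12 3-fluoro-2,6-bis(hydroxymethyl)-4-(methoxymethoxy)phenol
Product: 13 [2-(benzyloxy)-4-fluoro-5-(methoxymethoxy)-1,3-phenylene]dimethanol
Conditions: BnBr (1.1 equiv), K2CO3, acetone, reflux
Reagents that add atoms: benzyl bromide BrCc1ccccc1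
Why: Williamson etherification that is selective for the phenol, since carbonate deprotonates the phenol but not the two benzylic alcohols.

Step 10
Reactants: 13 [2-(benzyloxy)-4-fluoro-5-(methoxymethoxy)-1,3-phenylene]dimethanol
Product: 14 2-(benzyloxy)-4-fluoro-5-(methoxymethoxy)isophthalaldehyde
Conditions: activated MnO2 (excess), CH2Cl2, rt
Reagents that add atoms: none
Why: MnO2 oxidises benzylic alcohols to aldehydes under neutral conditions without over-oxidation, which preserves the MOM ether and the C–F bond that becomes activated in this step.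

**Ring G nucleophile**

Step 11
Reactants: 15 3,4,5-tris(benzyloxy)benzaldehyde
Product: 17 3,4,5-tris(benzyloxy)phenol, via 3,4,5-tris(benzyloxy)phenyl formate 16 (not isolated)
Conditions: mCPBA, CH2Cl2, rt; then K2CO3 (cat.), MeOH, rt
Reagents that add atoms: meta-chloroperbenzoic acid OOC(=O)c1cccc(Cl)c1
Why: Baeyer–Villiger oxidation with aryl migration secured by the para benzyloxy donor, followed by base-catalysed formate methanolysis.

**Chain assembly from the G end**

Step 12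
Reactants: 17 3,4,5-tris(benzyloxy)phenol; 6 2-fluoro-5-(methoxymethoxy)isophthalaldehyde
Product: 18 rings G–F dialdehyde MOM ether
Conditions: K2CO3 (1.5 equiv), 6 (1.1 equiv), DMF, rt
Reagents that add atoms: none
Why: SNAr by addition–elimination through a Meisenheimer adduct stabilised by the two ortho formyl groups, with fluoride as nucleofuge and small planar CHO groups that leave the flanked carbon accessible.

Step 13
Reactants: 18 rings G–F dialdehyde MOM ether
Product: 19 rings G–F phenol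
Conditions: 3 M aq. HCl, THF, 50 °C
Reagents that add atoms: none
Why: Acid hydrolysis of the aryl MOM acetal, to which benzyl ethers, aldehydes and the diaryl ether are inert; no alcohol is used, so the aldehydes are not acetalised.

Step 14
Reactants: 19 rings G–F phenol; 14 2-(benzyloxy)-4-fluoro-5-(methoxymethoxy)isophthalaldehyde
Product: 20 rings G–F–E tetraaldehyde MOM ether
Conditions: K2CO3 (1.5 equiv), 14 (1.1 equiv), DMF, rt to 40 °C
Reagents that add atoms: none
Why: SNAr at C4 of 14, activated by the ortho (C3) and para (C1) formyl groups; the phenoxide of 19 is meta to its own CHO groups and so keeps its nucleophilicity, and fluoride leaves far more readily than the benzyloxy group at C2 or the aryloxy group already in the chain.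

Step 15
Reactants: 20 rings G–F–E tetraaldehyde MOM ether
Product: 21 rings G–F–E phenol
Conditions: 3 M aq. HCl, THF, 50 °C
Reagents that add atoms: none
Why: Acid hydrolysis of the MOM acetal as in step 13, selective over benzyl ethers and diaryl ethers.

Step 16
Reactants: 21 rings G–F–E phenol; 6 2-fluoro-5-(methoxymethoxy)isophthalaldehyde
Product: 22 rings G–F–E–D hexaaldehyde MOM ether
Conditions: K2CO3 (1.5 equiv), 6 (1.1 equiv), DMF, rt
Reagents that add atoms: none
Why: SNAr on the doubly ortho-formyl-activated fluoride as in step 12; the mild carbonate conditions favour fluoride displacement over exchange of the internal activated aryloxy groups.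

Step 17
Reactants: 22 rings G–F–E–D hexaaldehyde MOM ether
Product: 23 rings G–F–E–D phenol
Conditions: 3 M aq. HCl, THF, 50 °C
Reagents that add atoms: none
Why: Acid hydrolysis of the MOM acetal as in step 13.

Step 18
Reactants: 23 rings G–F–E–D phenol; 14 2-(benzyloxy)-4-fluoro-5-(methoxymethoxy)isophthalaldehyde
Product: 24 rings G–F–E–D–C octaaldehyde MOM ether
Conditions: K2CO3 (1.5 equiv), 14 (1.2 equiv), DMF, rt to 40 °C
Reagents that add atoms: none
Why: SNAr at the ortho/para-formyl-activated C4 of 14 as in step 14, run with the fluoride in slight excess and stopped at full conversion to keep aryloxide exchange in the chain from competing.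

Step 19
Reactants: 24 rings G–F–E–D–C octaaldehyde MOM ether
Product: 25 rings G–F–E–D–C phenol
Conditions: 3 M aq. HCl, THF, 50 °C
Reagents that add atoms: none
Why: Acid hydrolysis of the MOM acetal as in step 13.

Step 20
Reactants: 25 rings G–F–E–D–C phenol; 6 2-fluoro-5-(methoxymethoxy)isophthalaldehyde
Product: 26 rings G–F–E–D–C–B decaaldehyde MOM ether
Conditions: K2CO3 (1.5 equiv), 6 (1.2 equiv), DMF, rt
Reagents that add atoms: none
Why: SNAr on the doubly ortho-formyl-activated fluoride as in step 12.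

Step 21
Reactants: 26 rings G–F–E–D–C–B decaaldehyde MOM ether
Product: 27 rings G–F–E–D–C–B phenol
Conditions: 3 M aq. HCl, THF, 50 °C
Reagents that add atoms: none
Why: Acid hydrolysis of the MOM acetal as in step 13.

Step 22
Reactants: 27 rings G–F–E–D–C–B phenol; 7 5-(benzyloxy)-2-fluoroisophthalaldehyde
Product: 28 heptamer dodecaaldehyde hexabenzyl ether
Conditions: K2CO3 (1.5 equiv), 7 (1.3 equiv), DMF, rt
Reagents that add atoms: none
Why: SNAr on the doubly ortho-formyl-activated fluoride of the ring A monomer, which needs no removable group because the chain ends here.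

**Unveiling of the hydroxyls**

Step 23
Reactants: 28 heptamer dodecaaldehyde hexabenzyl ether
Product: 30 hexabenzyl ether of the target with twelve free hydroxyls, via heptamer dodecaformate 29 (not isolated)
Conditions: mCPBA (2 equiv per CHO), CH2Cl2, 0 °C to rt, Ar; Me2S quench; then HCl (from AcCl) in degassed MeOH/THF, rt, Ar
Reagents that add atoms: meta-chloroperbenzoic acid OOC(=O)c1cccc(Cl)c1
Why: Proposed new method: each formyl group adds the peracid to a Criegee adduct whose aryl group shifts from carbon to oxygen with loss of 3-chlorobenzoate, leaving an aryl formate that acid methanolysis cleaves to the phenol and methyl formate; twelve such events on one oligomer have no precedent in this multiplicity. The closest known reaction type is the Baeyer–Villiger (Dakin-type) oxidation of a 2-aryloxy- or 2-alkoxybenzaldehyde to the phenol, the usual sequel to a formyl-activated SNAr diaryl ether synthesis, known for one or two formyl groups per substrate. No ring closes and no stereocentre arises. The selectivity needed is aryl over hydride migration at all twelve adducts; it is secured by an oxygen substituent ortho to every formyl-bearing carbon (aryloxy in rings A, B, D and F; benzyloxy plus an ortho or para aryloxy in rings C and E), and each formate formed makes its ring more electron-rich, so the second oxidation on a ring should be easier than the first. The new oxygens stay acylated until the peracid is destroyed, which shields the rings from over-oxidation, and since ring A carries a benzyl ether the methanolysis sets free only methyl formate and no formaldehyde equivalent that could alkylate the phloroglucinol- and pyrogallol-type rings.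

Step 24
Reactants: 30 hexabenzyl ether of the target with twelve free hydroxyls
Product: 31 target CNP0292517.0
Conditions: H2 (1 atm), Pd/C, degassed THF/MeOH, rt; filtration and concentration under Ar
Reagents that add atoms: none
Why: Catalytic hydrogenolysis of benzyl ethers, to which diaryl ethers and phenols are inert; oxygen is excluded because the polyhydroxylated rings autoxidise readily.

**Compound list**

1 | 4-fluoro-3,5-dimethylphenol | Cc1cc(O)cc(C)c1F | starting material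
2 | 4-fluoro-3,5-dimethylphenyl acetate | CC(=O)Oc1cc(C)c(F)c(C)c1 | intermediate
3 | 3,5-bis(dibromomethyl)-4-fluorophenyl acetate | CC(=O)Oc1cc(C(Br)Br)c(F)c(C(Br)Br)c1 | intermediate
4 | 4-fluoro-3,5-diformylphenyl acetate | CC(=O)Oc1cc(C=O)c(F)c(C=O)c1 | intermediate
5 | 2-fluoro-5-hydroxyisophthalaldehyde | Oc1cc(C=O)c(F)c(C=O)c1 | intermediate
6 | 2-fluoro-5-(methoxymethoxy)isophthalaldehyde (monomer for rings B, D, F) | COCOc1cc(C=O)c(F)c(C=O)c1 | intermediate
7 | 5-(benzyloxy)-2-fluoroisophthalaldehyde (monomer for ring A) | O=Cc1cc(OCc2ccccc2)cc(C=O)c1F | intermediate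
8 | 3-fluoro-4-hydroxybenzaldehyde | O=Cc1ccc(O)c(F)c1 | starting material
9 | 3-fluoro-4-(methoxymethoxy)benzaldehyde | COCOc1ccc(C=O)cc1F | intermediate
10 | 3-fluoro-4-(methoxymethoxy)phenyl formate | COCOc1ccc(OC=O)cc1F | intermediate
11 | 3-fluoro-4-(methoxymethoxy)phenol | COCOc1ccc(O)cc1F | intermediate
12 | 3-fluoro-2,6-bis(hydroxymethyl)-4-(methoxymethoxy)phenol | COCOc1cc(CO)c(O)c(CO)c1F | intermediate
13 | [2-(benzyloxy)-4-fluoro-5-(methoxymethoxy)-1,3-phenylene]dimethanol | COCOc1cc(CO)c(OCc2ccccc2)c(CO)c1F | intermediate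
14 | 2-(benzyloxy)-4-fluoro-5-(methoxymethoxy)isophthalaldehyde (monomer for rings C, E) | COCOc1cc(C=O)c(OCc2ccccc2)c(C=O)c1F | intermediate
15 | 3,4,5-tris(benzyloxy)benzaldehyde | O=Cc1cc(OCc2ccccc2)c(OCc2ccccc2)c(OCc2ccccc2)c1 | starting material
16 | 3,4,5-tris(benzyloxy)phenyl formate | O=COc1cc(OCc2ccccc2)c(OCc2ccccc2)c(OCc2ccccc2)c1 | intermediate
17 | 3,4,5-tris(benzyloxy)phenol (ring G) | Oc1cc(OCc2ccccc2)c(OCc2ccccc2)c(OCc2ccccc2)c1 | intermediate
18 | rings G–F dialdehyde MOM ether: 5-(methoxymethoxy)-2-[3,4,5-tris(benzyloxy)phenoxy]isophthalaldehyde | COCOc1cc(C=O)c(Oc2cc(OCc3ccccc3)c(OCc3ccccc3)c(OCc3ccccc3)c2)c(C=O)c1 | intermediate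
19 | rings G–F phenol: 5-hydroxy-2-[3,4,5-tris(benzyloxy)phenoxy]isophthalaldehyde | Oc1cc(C=O)c(Oc2cc(OCc3ccccc3)c(OCc3ccccc3)c(OCc3ccccc3)c2)c(C=O)c1 | intermediate
20 | rings G–F–E tetraaldehyde MOM ether: 2-(benzyloxy)-4-{3,5-diformyl-4-[3,4,5-tris(benzyloxy)phenoxy]phenoxy}-5-(methoxymethoxy)isophthalaldehyde | COCOc1cc(C=O)c(OCc2ccccc2)c(C=O)c1Oc1cc(C=O)c(Oc2cc(OCc3ccccc3)c(OCc3ccccc3)c(OCc3ccccc3)c2)c(C=O)c1 | intermediate
21 | rings G–F–E phenol: 20 with OH in place of the MOM ether | Oc1cc(C=O)c(OCc2ccccc2)c(C=O)c1Oc1cc(C=O)c(Oc2cc(OCc3ccccc3)c(OCc3ccccc3)c(OCc3ccccc3)c2)c(C=O)c1 | intermediate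
22 | rings G–F–E–D hexaaldehyde MOM ether: 5-(methoxymethoxy)isophthalaldehyde whose C2 carries the ring E phenol oxygen of 21 | COCOc1cc(C=O)c(Oc2cc(C=O)c(OCc3ccccc3)c(C=O)c2Oc2cc(C=O)c(Oc3cc(OCc4ccccc4)c(OCc4ccccc4)c(OCc4ccccc4)c3)c(C=O)c2)c(C=O)c1 | intermediate
23 | rings G–F–E–D phenol: 22 with OH in place of the MOM ether | Oc1cc(C=O)c(Oc2cc(C=O)c(OCc3ccccc3)c(C=O)c2Oc2cc(C=O)c(Oc3cc(OCc4ccccc4)c(OCc4ccccc4)c(OCc4ccccc4)c3)c(C=O)c2)c(C=O)c1 | intermediate
24 | rings G–F–E–D–C octaaldehyde MOM ether: 2-(benzyloxy)-5-(methoxymethoxy)isophthalaldehyde whose C4 carries the ring D phenol oxygen of 23 | COCOc1cc(C=O)c(OCc2ccccc2)c(C=O)c1Oc1cc(C=O)c(Oc2cc(C=O)c(OCc3ccccc3)c(C=O)c2Oc2cc(C=O)c(Oc3cc(OCc4ccccc4)c(OCc4ccccc4)c(OCc4ccccc4)c3)c(C=O)c2)c(C=O)c1 | intermediate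
25 | rings G–F–E–D–C phenol: 24 with OH in place of the MOM ether | Oc1cc(C=O)c(OCc2ccccc2)c(C=O)c1Oc1cc(C=O)c(Oc2cc(C=O)c(OCc3ccccc3)c(C=O)c2Oc2cc(C=O)c(Oc3cc(OCc4ccccc4)c(OCc4ccccc4)c(OCc4ccccc4)c3)c(C=O)c2)c(C=O)c1 | intermediate
26 | rings G–F–E–D–C–B decaaldehyde MOM ether: 5-(methoxymethoxy)isophthalaldehyde whose C2 carries the ring C phenol oxygen of 25 | COCOc1cc(C=O)c(Oc2cc(C=O)c(OCc3ccccc3)c(C=O)c2Oc2cc(C=O)c(Oc3cc(C=O)c(OCc4ccccc4)c(C=O)c3Oc3cc(C=O)c(Oc4cc(OCc5ccccc5)c(OCc5ccccc5)c(OCc5ccccc5)c4)c(C=O)c3)c(C=O)c2)c(C=O)c1 | intermediate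
27 | rings G–F–E–D–C–B phenol: 26 with OH in place of the MOM ether | Oc1cc(C=O)c(Oc2cc(C=O)c(OCc3ccccc3)c(C=O)c2Oc2cc(C=O)c(Oc3cc(C=O)c(OCc4ccccc4)c(C=O)c3Oc3cc(C=O)c(Oc4cc(OCc5ccccc5)c(OCc5ccccc5)c(OCc5ccccc5)c4)c(C=O)c3)c(C=O)c2)c(C=O)c1 | intermediate
28 | heptamer dodecaaldehyde hexabenzyl ether: 5-(benzyloxy)isophthalaldehyde (ring A) whose C2 carries the ring B phenol oxygen of 27 | O=Cc1cc(OCc2ccccc2)cc(C=O)c1Oc1cc(C=O)c(Oc2cc(C=O)c(OCc3ccccc3)c(C=O)c2Oc2cc(C=O)c(Oc3cc(C=O)c(OCc4ccccc4)c(C=O)c3Oc3cc(C=O)c(Oc4cc(OCc5ccccc5)c(OCc5ccccc5)c(OCc5ccccc5)c4)c(C=O)c3)c(C=O)c2)c(C=O)c1 | intermediate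
29 | heptamer dodecaformate: 28 with OCHO in place of each of the twelve CHO groups | O=COc1cc(OCc2ccccc2)cc(OC=O)c1Oc1cc(OC=O)c(Oc2cc(OC=O)c(OCc3ccccc3)c(OC=O)c2Oc2cc(OC=O)c(Oc3cc(OC=O)c(OCc4ccccc4)c(OC=O)c3Oc3cc(OC=O)c(Oc4cc(OCc5ccccc5)c(OCc5ccccc5)c(OCc5ccccc5)c4)c(OC=O)c3)c(OC=O)c2)c(OC=O)c1 | intermediate
30 | hexabenzyl ether of the target: twelve free OH, benzyl ethers at ring A C4, ring C C4, ring E C4 and ring G C3, C4, C5 | Oc1cc(OCc2ccccc2)cc(O)c1Oc1cc(O)c(Oc2cc(O)c(OCc3ccccc3)c(O)c2Oc2cc(O)c(Oc3cc(O)c(OCc4ccccc4)c(O)c3Oc3cc(O)c(Oc4cc(OCc5ccccc5)c(OCc5ccccc5)c(OCc5ccccc5)c4)c(O)c3)c(O)c2)c(O)c1 | intermediate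
31 | target CNP0292517.0, heptameric phlorethol with eighteen OH and six diaryl ether links, achiral | Oc1cc(O)c(Oc2cc(O)c(Oc3cc(O)c(O)c(O)c3Oc3cc(O)c(Oc4cc(O)c(O)c(O)c4Oc4cc(O)c(Oc5cc(O)c(O)c(O)c5)c(O)c4)c(O)c3)c(O)c2)c(O)c1 | target

**Count**

Total steps: 24. Longest linear sequence: 17 steps (steps 1 to 4, then 12 to 24).

**Steps most likely to fail**

Step 23 (twelvefold Baeyer–Villiger oxidation). With twelve sites on one molecule, hydride instead of aryl migration at a few Criegee adducts, stalling on rings that are still electron-poor, or over-oxidation of rings that have already become electron-rich would each leave a mixture that cannot be separated. The fallback keeps the same CHO-to-OH conversion but spreads it over the chain growth, two formyl groups at a time, which is the known double Baeyer–Villiger oxidation of a 2-aryloxyisophthalaldehyde; it sets out from 18 and comes back to the route at 31.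
- Ring F: dialdehyde 18 would be oxidised with mCPBA to the dimer bis-formate F1, methanolysed (Et3N, MeOH, Ar) to the dimer diol F2, benzylated (BnBr, K2CO3, DMF) to the dimer bis(benzyl ether) F3 and freed from the MOM group (3 M HCl, THF) as the dimer phenol F4.
- Ring E: SNAr of F4 on 14 would give the trimer dialdehyde F5, and the same four operations the trimer bis-formate F6, the trimer diol F7, the trimer benzyl ether F8 and the trimer phenol F9.
- Ring D: coupling of F9 with 6 would give the tetramer dialdehyde F10, then the tetramer bis-formate F11, the tetramer diol F12, the tetramer benzyl ether F13 and the tetramer phenol F14.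
- Ring C: coupling of F14 with 14 would give the pentamer dialdehyde F15, then the pentamer bis-formate F16, the pentamer diol F17, the pentamer benzyl ether F18 and the pentamer phenol F19.
- Ring B: coupling of F19 with 6 would give the hexamer dialdehyde F20, then the hexamer bis-formate F21, the hexamer diol F22, the hexamer benzyl ether F23 and the hexamer phenol F24.
- Ring A: SNAr of F24 on 7 would give the heptamer dialdehyde F25, mCPBA the heptamer bis-formate F26 and HCl in methanol the heptamer diol F27, which carries sixteen benzyl ethers and would be hydrogenolysed (H2, Pd/C) to 31.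

Every nucleophile is then an electron-rich phenoxide and no activated aryl ether remains in the chain, at the price of a markedly longer sequence.

Step 18 (SNAr of the hexaaldehyde phenoxide on the more hindered, less activated fluoride 14). The phenoxide may attack an internal formyl-activated ether carbon instead of the C–F carbon, so that aryloxide is exchanged and the chain is cut and scrambled, or the coupling may stall. The fallback masks the activating groups of the chain before the coupling; it sets out from 23 and comes back at 25. Phenol 23 would be converted with HC(OMe)3 and TsOH (cat.) in MeOH into the hexakis(dimethyl acetal) phenol F28, whose ether carbons are no longer activated and whose phenoxide is more nucleophilic. SNAr on 14 (K2CO3, DMF) would give the acetal-masked pentamer F29, and aqueous HCl in THF would remove the six acetals together with the MOM group to deliver 25.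

Step 8 (double ortho-hydroxymethylation). Substitution may stop after the less hindered ortho position, the other one lying between OH and F, or run on to methylene-bridged phenol–formaldehyde oligomers. The fallback brings in the two carbons by cross-coupling instead of electrophilic substitution; it sets out from 11 and comes back at 14. NBS (2.1 equiv, MeCN, 0 °C) would give the dibromophenol F30, and BnBr with K2CO3 the dibromo benzyl ether F31. Double Suzuki–Miyaura coupling with potassium vinyltrifluoroborate (PdCl2(dppf), Cs2CO3, THF/H2O, 80 °C) would give the divinyl arene F32, and Lemieux–Johnson cleavage (OsO4 cat., NaIO4, 2,6-lutidine, dioxane/H2O) the dialdehyde 14.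

**Further compounds**

F1 | step 23 | dimer bis-formate: 5-(methoxymethoxy)-2-[3,4,5-tris(benzyloxy)phenoxy]-1,3-phenylene diformate | COCOc6cc(OC=O)c(Oc7cc(OCc9ccccc9)c(OCc9ccccc9)c(OCc9ccccc9)c7)c(OC=O)c6
F2 | step 23 | dimer diol: 5-(methoxymethoxy)-2-[3,4,5-tris(benzyloxy)phenoxy]benzene-1,3-diol | COCOc6cc(O)c(Oc7cc(OCc9ccccc9)c(OCc9ccccc9)c(OCc9ccccc9)c7)c(O)c6
F3 | step 23 | dimer bis(benzyl ether): 1,3-bis(benzyloxy)-5-(methoxymethoxy)-2-[3,4,5-tris(benzyloxy)phenoxy]benzene | COCOc6cc(OCc9ccccc9)c(Oc7cc(OCc9ccccc9)c(OCc9ccccc9)c(OCc9ccccc9)c7)c(OCc9ccccc9)c6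
F4 | step 23 | dimer phenol: 3,5-bis(benzyloxy)-4-[3,4,5-tris(benzyloxy)phenoxy]phenol | Oc6cc(OCc9ccccc9)c(Oc7cc(OCc9ccccc9)c(OCc9ccccc9)c(OCc9ccccc9)c7)c(OCc9ccccc9)c6
F5 | step 23 | trimer dialdehyde: 14 with the phenoxy residue of F4 in place of F | COCOc5cc(C=O)c(OCc9ccccc9)c(C=O)c5Oc6cc(OCc9ccccc9)c(Oc7cc(OCc9ccccc9)c(OCc9ccccc9)c(OCc9ccccc9)c7)c(OCc9ccccc9)c6
F6 | step 23 | trimer bis-formate: F5 with OCHO in place of both CHO | COCOc5cc(OC=O)c(OCc9ccccc9)c(OC=O)c5Oc6cc(OCc9ccccc9)c(Oc7cc(OCc9ccccc9)c(OCc9ccccc9)c(OCc9ccccc9)c7)c(OCc9ccccc9)c6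
F7 | step 23 | trimer diol: F6 with OH in place of both OCHO | COCOc5cc(O)c(OCc9ccccc9)c(O)c5Oc6cc(OCc9ccccc9)c(Oc7cc(OCc9ccccc9)c(OCc9ccccc9)c(OCc9ccccc9)c7)c(OCc9ccccc9)c6
F8 | step 23 | trimer benzyl ether: F7 with both OH benzylated | COCOc5cc(OCc9ccccc9)c(OCc9ccccc9)c(OCc9ccccc9)c5Oc6cc(OCc9ccccc9)c(Oc7cc(OCc9ccccc9)c(OCc9ccccc9)c(OCc9ccccc9)c7)c(OCc9ccccc9)c6
F9 | step 23 | trimer phenol: F8 with OH in place of the MOM ether | Oc5cc(OCc9ccccc9)c(OCc9ccccc9)c(OCc9ccccc9)c5Oc6cc(OCc9ccccc9)c(Oc7cc(OCc9ccccc9)c(OCc9ccccc9)c(OCc9ccccc9)c7)c(OCc9ccccc9)c6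
F10 | step 23 | tetramer dialdehyde: 6 with the phenoxy residue of F9 in place of F | COCOc4cc(C=O)c(Oc5cc(OCc9ccccc9)c(OCc9ccccc9)c(OCc9ccccc9)c5Oc6cc(OCc9ccccc9)c(Oc7cc(OCc9ccccc9)c(OCc9ccccc9)c(OCc9ccccc9)c7)c(OCc9ccccc9)c6)c(C=O)c4
F11 | step 23 | tetramer bis-formate: F10 with OCHO in place of both CHO | COCOc4cc(OC=O)c(Oc5cc(OCc9ccccc9)c(OCc9ccccc9)c(OCc9ccccc9)c5Oc6cc(OCc9ccccc9)c(Oc7cc(OCc9ccccc9)c(OCc9ccccc9)c(OCc9ccccc9)c7)c(OCc9ccccc9)c6)c(OC=O)c4
F12 | step 23 | tetramer diol: F11 with OH in place of both OCHO | COCOc4cc(O)c(Oc5cc(OCc9ccccc9)c(OCc9ccccc9)c(OCc9ccccc9)c5Oc6cc(OCc9ccccc9)c(Oc7cc(OCc9ccccc9)c(OCc9ccccc9)c(OCc9ccccc9)c7)c(OCc9ccccc9)c6)c(O)c4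
F13 | step 23 | tetramer benzyl ether: F12 with both OH benzylated | COCOc4cc(OCc9ccccc9)c(Oc5cc(OCc9ccccc9)c(OCc9ccccc9)c(OCc9ccccc9)c5Oc6cc(OCc9ccccc9)c(Oc7cc(OCc9ccccc9)c(OCc9ccccc9)c(OCc9ccccc9)c7)c(OCc9ccccc9)c6)c(OCc9ccccc9)c4
F14 | step 23 | tetramer phenol: F13 with OH in place of the MOM ether | Oc4cc(OCc9ccccc9)c(Oc5cc(OCc9ccccc9)c(OCc9ccccc9)c(OCc9ccccc9)c5Oc6cc(OCc9ccccc9)c(Oc7cc(OCc9ccccc9)c(OCc9ccccc9)c(OCc9ccccc9)c7)c(OCc9ccccc9)c6)c(OCc9ccccc9)c4
F15 | step 23 | pentamer dialdehyde: 14 with the phenoxy residue of F14 in place of F | COCOc3cc(C=O)c(OCc9ccccc9)c(C=O)c3Oc4cc(OCc9ccccc9)c(Oc5cc(OCc9ccccc9)c(OCc9ccccc9)c(OCc9ccccc9)c5Oc6cc(OCc9ccccc9)c(Oc7cc(OCc9ccccc9)c(OCc9ccccc9)c(OCc9ccccc9)c7)c(OCc9ccccc9)c6)c(OCc9ccccc9)c4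
F16 | step 23 | pentamer bis-formate: F15 with OCHO in place of both CHO | COCOc3cc(OC=O)c(OCc9ccccc9)c(OC=O)c3Oc4cc(OCc9ccccc9)c(Oc5cc(OCc9ccccc9)c(OCc9ccccc9)c(OCc9ccccc9)c5Oc6cc(OCc9ccccc9)c(Oc7cc(OCc9ccccc9)c(OCc9ccccc9)c(OCc9ccccc9)c7)c(OCc9ccccc9)c6)c(OCc9ccccc9)c4
F17 | step 23 | pentamer diol: F16 with OH in place of both OCHO | COCOc3cc(O)c(OCc9ccccc9)c(O)c3Oc4cc(OCc9ccccc9)c(Oc5cc(OCc9ccccc9)c(OCc9ccccc9)c(OCc9ccccc9)c5Oc6cc(OCc9ccccc9)c(Oc7cc(OCc9ccccc9)c(OCc9ccccc9)c(OCc9ccccc9)c7)c(OCc9ccccc9)c6)c(OCc9ccccc9)c4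
F18 | step 23 | pentamer benzyl ether: F17 with both OH benzylated | COCOc3cc(OCc9ccccc9)c(OCc9ccccc9)c(OCc9ccccc9)c3Oc4cc(OCc9ccccc9)c(Oc5cc(OCc9ccccc9)c(OCc9ccccc9)c(OCc9ccccc9)c5Oc6cc(OCc9ccccc9)c(Oc7cc(OCc9ccccc9)c(OCc9ccccc9)c(OCc9ccccc9)c7)c(OCc9ccccc9)c6)c(OCc9ccccc9)c4
F19 | step 23 | pentamer phenol: F18 with OH in place of the MOM ether | Oc3cc(OCc9ccccc9)c(OCc9ccccc9)c(OCc9ccccc9)c3Oc4cc(OCc9ccccc9)c(Oc5cc(OCc9ccccc9)c(OCc9ccccc9)c(OCc9ccccc9)c5Oc6cc(OCc9ccccc9)c(Oc7cc(OCc9ccccc9)c(OCc9ccccc9)c(OCc9ccccc9)c7)c(OCc9ccccc9)c6)c(OCc9ccccc9)c4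
F20 | step 23 | hexamer dialdehyde: 6 with the phenoxy residue of F19 in place of F | COCOc2cc(C=O)c(Oc3cc(OCc9ccccc9)c(OCc9ccccc9)c(OCc9ccccc9)c3Oc4cc(OCc9ccccc9)c(Oc5cc(OCc9ccccc9)c(OCc9ccccc9)c(OCc9ccccc9)c5Oc6cc(OCc9ccccc9)c(Oc7cc(OCc9ccccc9)c(OCc9ccccc9)c(OCc9ccccc9)c7)c(OCc9ccccc9)c6)c(OCc9ccccc9)c4)c(C=O)c2
F21 | step 23 | hexamer bis-formate: F20 with OCHO in place of both CHO | COCOc2cc(OC=O)c(Oc3cc(OCc9ccccc9)c(OCc9ccccc9)c(OCc9ccccc9)c3Oc4cc(OCc9ccccc9)c(Oc5cc(OCc9ccccc9)c(OCc9ccccc9)c(OCc9ccccc9)c5Oc6cc(OCc9ccccc9)c(Oc7cc(OCc9ccccc9)c(OCc9ccccc9)c(OCc9ccccc9)c7)c(OCc9ccccc9)c6)c(OCc9ccccc9)c4)c(OC=O)c2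
F22 | step 23 | hexamer diol: F21 with OH in place of both OCHO | COCOc2cc(O)c(Oc3cc(OCc9ccccc9)c(OCc9ccccc9)c(OCc9ccccc9)c3Oc4cc(OCc9ccccc9)c(Oc5cc(OCc9ccccc9)c(OCc9ccccc9)c(OCc9ccccc9)c5Oc6cc(OCc9ccccc9)c(Oc7cc(OCc9ccccc9)c(OCc9ccccc9)c(OCc9ccccc9)c7)c(OCc9ccccc9)c6)c(OCc9ccccc9)c4)c(O)c2
F23 | step 23 | hexamer benzyl ether: F22 with both OH benzylated | COCOc2cc(OCc9ccccc9)c(Oc3cc(OCc9ccccc9)c(OCc9ccccc9)c(OCc9ccccc9)c3Oc4cc(OCc9ccccc9)c(Oc5cc(OCc9ccccc9)c(OCc9ccccc9)c(OCc9ccccc9)c5Oc6cc(OCc9ccccc9)c(Oc7cc(OCc9ccccc9)c(OCc9ccccc9)c(OCc9ccccc9)c7)c(OCc9ccccc9)c6)c(OCc9ccccc9)c4)c(OCc9ccccc9)c2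
F24 | step 23 | hexamer phenol: F23 with OH in place of the MOM ether | Oc2cc(OCc9ccccc9)c(Oc3cc(OCc9ccccc9)c(OCc9ccccc9)c(OCc9ccccc9)c3Oc4cc(OCc9ccccc9)c(Oc5cc(OCc9ccccc9)c(OCc9ccccc9)c(OCc9ccccc9)c5Oc6cc(OCc9ccccc9)c(Oc7cc(OCc9ccccc9)c(OCc9ccccc9)c(OCc9ccccc9)c7)c(OCc9ccccc9)c6)c(OCc9ccccc9)c4)c(OCc9ccccc9)c2
F25 | step 23 | heptamer dialdehyde: 7 with the phenoxy residue of F24 in place of F | O=Cc1cc(OCc9ccccc9)cc(C=O)c1Oc2cc(OCc9ccccc9)c(Oc3cc(OCc9ccccc9)c(OCc9ccccc9)c(OCc9ccccc9)c3Oc4cc(OCc9ccccc9)c(Oc5cc(OCc9ccccc9)c(OCc9ccccc9)c(OCc9ccccc9)c5Oc6cc(OCc9ccccc9)c(Oc7cc(OCc9ccccc9)c(OCc9ccccc9)c(OCc9ccccc9)c7)c(OCc9ccccc9)c6)c(OCc9ccccc9)c4)c(OCc9ccccc9)c2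
F26 | step 23 | heptamer bis-formate: F25 with OCHO in place of both CHO | O=COc1cc(OCc9ccccc9)cc(OC=O)c1Oc2cc(OCc9ccccc9)c(Oc3cc(OCc9ccccc9)c(OCc9ccccc9)c(OCc9ccccc9)c3Oc4cc(OCc9ccccc9)c(Oc5cc(OCc9ccccc9)c(OCc9ccccc9)c(OCc9ccccc9)c5Oc6cc(OCc9ccccc9)c(Oc7cc(OCc9ccccc9)c(OCc9ccccc9)c(OCc9ccccc9)c7)c(OCc9ccccc9)c6)c(OCc9ccccc9)c4)c(OCc9ccccc9)c2
F27 | step 23 | heptamer diol: hexadecabenzyl ether of the target with free OH at ring A C2 and C6 | Oc1cc(OCc9ccccc9)cc(O)c1Oc2cc(OCc9ccccc9)c(Oc3cc(OCc9ccccc9)c(OCc9ccccc9)c(OCc9ccccc9)c3Oc4cc(OCc9ccccc9)c(Oc5cc(OCc9ccccc9)c(OCc9ccccc9)c(OCc9ccccc9)c5Oc6cc(OCc9ccccc9)c(Oc7cc(OCc9ccccc9)c(OCc9ccccc9)c(OCc9ccccc9)c7)c(OCc9ccccc9)c6)c(OCc9ccccc9)c4)c(OCc9ccccc9)c2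
F28 | step 18 | hexakis(dimethyl acetal) phenol: 23 with CH(OCH3)2 in place of each of the six CHO groups | Oc1cc(C(OC)OC)c(Oc2cc(C(OC)OC)c(OCc3ccccc3)c(C(OC)OC)c2Oc2cc(C(OC)OC)c(Oc3cc(OCc4ccccc4)c(OCc4ccccc4)c(OCc4ccccc4)c3)c(C(OC)OC)c2)c(C(OC)OC)c1
F29 | step 18 | acetal-masked pentamer: 14 with the phenoxy residue of F28 in place of F | COCOc1cc(C=O)c(OCc2ccccc2)c(C=O)c1Oc1cc(C(OC)OC)c(Oc2cc(C(OC)OC)c(OCc3ccccc3)c(C(OC)OC)c2Oc2cc(C(OC)OC)c(Oc3cc(OCc4ccccc4)c(OCc4ccccc4)c(OCc4ccccc4)c3)c(C(OC)OC)c2)c(C(OC)OC)c1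
F30 | step 8 | dibromophenol: 2,6-dibromo-3-fluoro-4-(methoxymethoxy)phenol | COCOc1cc(Br)c(O)c(Br)c1F
F31 | step 8 | dibromo benzyl ether: 2-(benzyloxy)-1,3-dibromo-4-fluoro-5-(methoxymethoxy)benzene | COCOc1cc(Br)c(OCc2ccccc2)c(Br)c1F
F32 | step 8 | divinyl arene: 2-(benzyloxy)-4-fluoro-5-(methoxymethoxy)-1,3-divinylbenzene | COCOc1cc(C=C)c(OCc2ccccc2)c(C=C)c1F
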